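**Retrosynthetic overview**
1. Numbering follows the target: ring C1 (C=O), C2=C3, C4, C5 (carbinol), C6; side chain C1' (CH2), C2' (C=O).
2. Ring order: the single six-membered carbocycle is never closed in the route. It is bought as phloroglucinol, dearomatised by one hydride to 5-hydroxycyclohexane-1,3-dione and O-silylated twice. Its C3–O group later serves as the leaving group that creates C2=C3.
3. Key disconnection C1'–C5: a counteranion-controlled Mukaiyama addition joins the terminal enol silane of (10Z)-nonadec-10-en-2-one (from oleic acid and MeLi) to this racemic vinylogous silyl ester.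
4. Enabling feature: O–C5–C6–C1=O is a 1,3-dioxygenated three-carbon unit of the ring, and C3 lies opposite C6. With the same silyl group on both oxygens, C1–C6–C5 becomes a meso allyl cation with enantiotopic termini. Both enantiomers of the precursor therefore funnel into one intermediate, and 1,2- and 1,4-attack are the same event.
5. Endgame: desilylation, then mesylation/E1cB, which erases C3 and merges its epimers.

Key step: step 5

Assumption: the sense of induction of the confined acid in step 5 cannot be derived from a model, so it is to be established in the first experiment, both enantiomers of the acid being equally accessible; the relay centre C3 is drawn for the expected anti attack.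

**Step 1**
Reactants: 1 phloroglucinol
Product: 2 5-hydroxycyclohexane-1,3-dione
Conditions: NaBH4, H2O, N2, 0 °C to rt; then 1 M HCl to pH 4 at 0 °C, EtOAc extraction
Reagents that add atoms: none
Why: Borohydride carbonyl reduction; in the weakly basic medium the phloroglucinolate reacts through its keto tautomer, and after one hydride transfer the ring is a vinylogous carboxylate that resists further reduction, so the reaction should stop at achiral 2, whose carbinol carbon lies on a mirror plane.

**Step 2**
Reactants: 2 5-hydroxycyclohexane-1,3-dione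
Product: 3 rac-3,5-bis(triethylsilyloxy)cyclohex-2-en-1-one
Conditions: Et3SiCl (2.2 equiv), imidazole, DMF, 0 °C; pentane / cold aq. NaHCO3, bulb-to-bulb distillation
Reagents that add atoms: chlorotriethylsilane, CC[Si](CC)(CC)Cl
Why: Standard O-silylation (silyl chloride plus imidazole) of the secondary alcohol and of the acidic 1,3-dione enol gives the vinylogous silyl ester as a racemate, whose configuration is irrelevant because step 5 erases it.

**Step 3**
Reactants: 4 oleic acid
Product: 6 (10Z)-nonadec-10-en-2-one, via dilithium gem-diolate 5 (not isolated)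
Conditions: MeLi (2.2 equiv), Et2O, 0 °C; poured into cold 1 M HCl
Reagents that add atoms: methyllithium, [Li]C
Why: Addition of an organolithium reagent to a lithium carboxylate; gem-diolate 5 persists until the acidic quench, so only one methyl group is taken up, and the isolated Z-alkene is inert to MeLi.

**Step 4**
Reactants: 6 (10Z)-nonadec-10-en-2-one
Product: 8 triethyl[(10Z)-nonadeca-1,10-dien-2-yloxy]silane, via lithium enolate 7 (not isolated)
Conditions: LiN(iPr)2, THF, −78 °C; Et3SiCl, −78 °C to rt; pentane / cold aq. NaHCO3
Reagents that add atoms: chlorotriethylsilane, CC[Si](CC)(CC)Cl; LiN(iPr)2, [Li]N(C(C)C)C(C)C (lithium in intermediate 7 only)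
Why: Kinetic deprotonation of the methyl ketone by the hindered amide at the less substituted carbon, followed by O-silylation, gives the terminal enol silane and thereby fixes which carbon forms the new bond.

**Step 5**
Reactants: 3 rac-3,5-bis(triethylsilyloxy)cyclohex-2-en-1-one; 8 triethyl[(10Z)-nonadeca-1,10-dien-2-yloxy]silane (1.3 equiv)
Product: 10 (10Z)-1-[(1R,5S)-1,3,5-tris(triethylsilyloxy)cyclohex-2-en-1-yl]nonadec-10-en-2-one, via meso allyl cation 9 (not isolated)
Conditions: IDPi acid (imidodiphosphorimidate from two homochiral 3,3'-diaryl-BINOL units, N-triflyl groups; 2 mol %) as the enantiomer that leads to (1R,5S)-10, toluene, −78 °C; Et3N quench at −78 °C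
Reagents that add atoms: none
Why: Proposed new method: the acid is silylated by 8 and hands Et3Si+ (the silyl group that 3 already carries) to the carbonyl oxygen of either enantiomer of 3, which makes C1–O and C5–O equivalent and gives the single meso 1,3-bis(silyloxy)allyl cation 9 (mirror plane through C6 and C3) inside the chiral pocket of the counteranion. The CH2 terminus of 8 attacks one of the two enantiotopic allyl termini, the resulting silyloxycarbenium ion returns Et3Si+ to the anion, and 10 forms from all atoms of 3 and 8, holding the C1'–C5 bond, the fully substituted carbinol carbon, the free C2' ketone and the C1 ketone masked as its enol silane. The closest known reaction types are the IDPi-catalysed Mukaiyama aldol addition of enol silanes to simple ketones and the silylium-catalysed Mukaiyama–Michael addition to enones, which coincide here; no ring is closed. C5 is controlled by the counteranion (choice of terminus and face), whereas C3 is only a relay: attack anti to the C3 silyloxy group should prevail, and attack on the other terminus from the syn face gives the C3 epimer of the same C5 configuration, so that both merge once C3 becomes sp2 in step 7. The step needs bond formation at the methyl-derived carbon only, activation of 3 in preference to the ketones present and survival of the allylic C5–O bond; these are secured by the regiodefined terminal enol silane, by the high Lewis basicity of the vinylogous silyl ester oxygen, and by low temperature together with an amine quench before warming.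

**Step 6**
Reactants: 10 (10Z)-1-[(1R,5S)-1,3,5-tris(triethylsilyloxy)cyclohex-2-en-1-yl]nonadec-10-en-2-one
Product: 11 (3R,5R)-3,5-dihydroxy-3-[(10Z)-2-oxononadec-10-en-1-yl]cyclohexan-1-one
Conditions: HF·pyridine, excess pyridine, THF, 0 °C
Reagents that add atoms: none
Why: Fluoride-driven Si–O cleavage under buffered conditions; the enol silane is the most labile group and should give the C1 ketone first, which removes the allylic activation of the C5–O bond before the secondary and tertiary silyl ethers fall, and neither stereocentre is touched.

**Step 7**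
Reactants: 11 (3R,5R)-3,5-dihydroxy-3-[(10Z)-2-oxononadec-10-en-1-yl]cyclohexan-1-one
Product: 13 (5R)-5-hydroxy-5-[(10Z)-2-oxononadec-10-en-1-yl]cyclohex-2-en-1-one, via secondary mesylate 12 (not isolated)
Conditions: MsCl (1.1 equiv), Et3N (3 equiv), CH2Cl2, −30 to 0 °C
Reagents that add atoms: methanesulfonyl chloride, CS(=O)(=O)Cl (in intermediate 12 only)
Why: Chemoselective sulfonylation of the secondary over the tertiary alcohol, followed by E1cB elimination through the C1/C2 enolate under the same mild amine base, gives the conjugated enone, erases the relay centre C3 (so any C3 epimer converges) and leaves C5 untouched.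

**Compound list**
1 | phloroglucinol (benzene-1,3,5-triol) | Oc1cc(O)cc(O)c1 | starting material
2 | 5-hydroxycyclohexane-1,3-dione (achiral) | OC1CC(=O)CC(=O)C1 | intermediate
3 | rac-3,5-bis(triethylsilyloxy)cyclohex-2-en-1-one | CC[Si](CC)(CC)OC1CC(=O)C=C(O[Si](CC)(CC)CC)C1 | intermediate
4 | oleic acid, (9Z)-octadec-9-enoic acid | CCCCCCCC/C=C\CCCCCCCC(=O)O | starting material
5 | dilithium (10Z)-nonadec-10-ene-2,2-diolate | CCCCCCCC/C=C\CCCCCCCC(C)([O-])[O-].[Li+].[Li+] | intermediate
6 | (10Z)-nonadec-10-en-2-one | CCCCCCCC/C=C\CCCCCCCC(C)=O | intermediate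
7 | lithium (10Z)-nonadeca-1,10-dien-2-olate | CCCCCCCC/C=C\CCCCCCCC(=C)[O-].[Li+] | intermediate
8 | triethyl[(10Z)-nonadeca-1,10-dien-2-yloxy]silane | CCCCCCCC/C=C\CCCCCCCC(=C)O[Si](CC)(CC)CC | intermediate
9 | meso 1,3,5-tris(triethylsilyloxy)cyclohexenyl cation (one resonance form; counterion is the IDPi anion) | CC[Si](CC)(CC)OC1CC(O[Si](CC)(CC)CC)=CC(=[O+][Si](CC)(CC)CC)C1 | intermediate
10 | (10Z)-1-[(1R,5S)-1,3,5-tris(triethylsilyloxy)cyclohex-2-en-1-yl]nonadec-10-en-2-one (tertiary and secondary silyloxy groups cis; side chain trans to the secondary one) | CCCCCCCC/C=C\CCCCCCCC(=O)C[C@]1(O[Si](CC)(CC)CC)C[C@@H](O[Si](CC)(CC)CC)CC(O[Si](CC)(CC)CC)=C1 | intermediate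
11 | (3R,5R)-3,5-dihydroxy-3-[(10Z)-2-oxononadec-10-en-1-yl]cyclohexan-1-one (cis-diol) | CCCCCCCC/C=C\CCCCCCCC(=O)C[C@]1(O)C[C@@H](O)CC(=O)C1 | intermediate
12 | (1R,3R)-3-hydroxy-5-oxo-3-[(10Z)-2-oxononadec-10-en-1-yl]cyclohexyl methanesulfonate | CCCCCCCC/C=C\CCCCCCCC(=O)C[C@]1(O)C[C@@H](OS(C)(=O)=O)CC(=O)C1 | intermediate
13 | (5R)-5-hydroxy-5-[(10Z)-2-oxononadec-10-en-1-yl]cyclohex-2-en-1-one | CCCCCCCC/C=C\CCCCCCCC(=O)C[C@]1(O)CC=CC(=O)C1 | target

**Step count**
- Total step count: 7.
- Longest linear sequence: 5 steps (1, 2, 5, 6, 7 or 3, 4, 5, 6, 7).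

**Steps most likely to fail**

**Step 5 (the labelled step).**
- The doubly oxygen-stabilised cation may react too slowly with a ketone-derived enol silane.
- Proton loss next to the cation, followed by loss of silanol from C3, would aromatise the ring.
- Silylium activation may ionise the new allylic C5–O bond.
- The two termini may be poorly discriminated.

The fallback uses known chemistry, sets out from 6 and comes back at 13. The stereocentre is no longer set during C–C bond formation. It is set afterwards, by enzymatic desymmetrisation of a meso compound. Bought all-cis-cyclohexane-1,3,5-triol F1 is silylated twice (TBSCl, imidazole) to all-cis-3,5-bis(tert-butyldimethylsilyloxy)cyclohexan-1-ol F2. This is oxidised with Dess–Martin periodinane to meso cis-3,5-bis(tert-butyldimethylsilyloxy)cyclohexan-1-one F3. Lithium enolate 7, made from 6 as in step 4, should add at −78 °C by equatorial attack to give the meso aldol adduct F4, with the side chain cis to both silyloxy groups. HF·pyridine should then give the meso triol F5. A lipase chosen by screening (Candida antarctica lipase B or Pseudomonas cepacia lipase, vinyl acetate) acetylates the enantiotopic hydroxyl group on the carbon that becomes C3, giving the monoacetate F6. Dess–Martin oxidation of the remaining secondary alcohol gives the β-acetoxy ketone F7, and Et3N in CH2Cl2 eliminates acetic acid to give 13.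

**Step 6.**
- Acid may ionise the tertiary allylic silyl ether before the enol silane has been cleaved.
- The free β,β'-dihydroxy ketone may dehydrate twice and aromatise.

The fallback sets out from 10 and comes back at 13. The order of events is changed so that the base-induced elimination runs while the tertiary oxygen is still protected and the free dihydroxy ketone is never formed. Only the enol silane is hydrolysed first (citric acid, MeOH, 0 °C), giving (3R,5R)-3,5-bis(triethylsilyloxy)-3-[(10Z)-2-oxononadec-10-en-1-yl]cyclohexan-1-one F8. DBU in CH2Cl2 then expels the C3 silanolate by E1cB, giving (5R)-5-(triethylsilyloxy)-5-[(10Z)-2-oxononadec-10-en-1-yl]cyclohex-2-en-1-one F9. A final buffered HF·pyridine treatment gives 13.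

**Step 1.**
- On acidification and isolation the reduced ring may lose water and return to an aromatic compound.
- Reduction may run on beyond the dihydro stage.

The fallback sets out from 1 and comes back at 3. The ring is reduced fully and then re-oxidised selectively, so the free hydroxy-dione is avoided. Exhaustive hydrogenation of 1 (H2, Raney Ni, EtOH) gives all-cis-cyclohexane-1,3,5-triol F10. One equivalent of Et3SiCl with imidazole gives all-cis-5-(triethylsilyloxy)cyclohexane-1,3-diol F11. Double Dess–Martin oxidation (NaHCO3 buffer) gives 5-(triethylsilyloxy)cyclohexane-1,3-dione F12. O-silylation of its enol (Et3SiCl, imidazole) gives 3.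

**Further compounds**
F1 | step 5 | all-cis-cyclohexane-1,3,5-triol (bought) | O[C@H]1C[C@@H](O)C[C@@H](O)C1
F2 | step 5 | all-cis-3,5-bis(tert-butyldimethylsilyloxy)cyclohexan-1-ol | O[C@H]1C[C@@H](O[Si](C)(C)C(C)(C)C)C[C@@H](O[Si](C)(C)C(C)(C)C)C1
F3 | step 5 | meso cis-3,5-bis(tert-butyldimethylsilyloxy)cyclohexan-1-one | O=C1C[C@@H](O[Si](C)(C)C(C)(C)C)C[C@@H](O[Si](C)(C)C(C)(C)C)C1
F4 | step 5 | meso aldol adduct, (10Z)-1-[1-hydroxy-cis-3,5-bis(tert-butyldimethylsilyloxy)cyclohexyl]nonadec-10-en-2-one, side chain cis to both silyloxy groups | CCCCCCCC/C=C\CCCCCCCC(=O)C[C@]1(O)C[C@H](O[Si](C)(C)C(C)(C)C)C[C@H](O[Si](C)(C)C(C)(C)C)C1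
F5 | step 5 | meso triol, (10Z)-1-(1,3,5-trihydroxycyclohexyl)nonadec-10-en-2-one, side chain cis to both secondary hydroxyl groups | CCCCCCCC/C=C\CCCCCCCC(=O)C[C@]1(O)C[C@H](O)C[C@H](O)C1
F6 | step 5 | monoacetate of F5, acetate on the carbon that becomes C3 | CCCCCCCC/C=C\CCCCCCCC(=O)C[C@]1(O)C[C@H](OC(C)=O)C[C@H](O)C1
F7 | step 5 | (1S,3R)-3-hydroxy-5-oxo-3-[(10Z)-2-oxononadec-10-en-1-yl]cyclohexyl acetate | CCCCCCCC/C=C\CCCCCCCC(=O)C[C@]1(O)C[C@H](OC(C)=O)CC(=O)C1
F8 | step 6 | (3R,5R)-3,5-bis(triethylsilyloxy)-3-[(10Z)-2-oxononadec-10-en-1-yl]cyclohexan-1-one | CCCCCCCC/C=C\CCCCCCCC(=O)C[C@]1(O[Si](CC)(CC)CC)C[C@@H](O[Si](CC)(CC)CC)CC(=O)C1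
F9 | step 6 | (5R)-5-(triethylsilyloxy)-5-[(10Z)-2-oxononadec-10-en-1-yl]cyclohex-2-en-1-one | CCCCCCCC/C=C\CCCCCCCC(=O)C[C@]1(O[Si](CC)(CC)CC)CC=CC(=O)C1
F10 | step 1 | all-cis-cyclohexane-1,3,5-triol (made from 1) | O[C@H]1C[C@@H](O)C[C@@H](O)C1
F11 | step 1 | all-cis-5-(triethylsilyloxy)cyclohexane-1,3-diol | O[C@H]1C[C@@H](O)C[C@@H](O[Si](CC)(CC)CC)C1
F12 | step 1 | 5-(triethylsilyloxy)cyclohexane-1,3-dione | CC[Si](CC)(CC)OC1CC(=O)CC(=O)C1
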